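**Retrosynthetic overview**

1. Selaginellin F (19) ⇐ triarylcarbinol 18 by acid-mediated loss of five MOM groups, one TBS group and water. The cyclohexadienone ring with its exocyclic C=C is a para-hydroxyphenyl carbinol in dehydrated form (fuchsone relationship).
2. 18 ⇐ one-pot three-component aryne coupling. The C1–C2 edge of the central benzene ring is the triple bond of aryne 16; the resorcinol-derived Grignard reagent 14 adds at C2, and the arylmagnesium formed at C1 attacks diaryl ketone 13, making the bond from ring C1 to the future methide carbon.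
3. Enabling feature: C1 and C2 of the central ring carry two adjacent carbon substituents (the triaryl carbon and the 2,4-dioxygenated ring), and C6, next to C1, carries the arylethynyl group, whose sp carbon steers the nucleophile to C2 and the carbanion to C1.
4. Aryne precursor 9 ⇐ Sonogashira coupling of alkyne 8 at the iodide of the bromo-fluoro-iodo benzyl silyl ether 5, which comes from 2-amino-4-bromo-3-fluorobenzoic acid 1 by iododediazoniation, reduction and silylation.
5. No ring is constructed; all five six-membered rings are bought as benzene rings. Order of events: alkyne, then aryne biaryl/carbinol coupling, then dearomatisation of one phenol ring to the quinone methide in the last step.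

Key step: step 9

Remark: the target has no stereocentre and is taken as the open quinone methide drawn; its possible ring-chain isomer (addition of the 2'-OH to the methide carbon) is assumed to revert to this form under the acidic equilibration of the last step.

**Route**

Step 1
Reactants: 1 2-amino-4-bromo-3-fluorobenzoic acid
Product: 3 4-bromo-3-fluoro-2-iodobenzoic acid, via diazonium chloride 2 (not isolated)
Conditions: NaNO2, 6 M HCl, MeCN/H2O, 0 °C; then KI, 0 °C → rt
Reagents that add atoms: potassium iodide [K+].[I-]
Why: Diazotisation of the anthranilic acid followed by iododediazoniation (Sandmeyer-type, no copper needed) should place iodine by ipso substitution exactly between the carboxyl group and fluorine.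

Step 2
Reactants: 3 4-bromo-3-fluoro-2-iodobenzoic acid
Product: 4 (4-bromo-3-fluoro-2-iodophenyl)methanol
Conditions: BH3·THF, THF, 0 °C → rt; aq. work-up
Reagents that add atoms: none
Why: Borane reduction of a carboxylic acid is chemoselective and should leave all three aryl–halogen bonds untouched.

Step 3
Reactants: 4 (4-bromo-3-fluoro-2-iodophenyl)methanol
Product: 5 tert-butyl[(4-bromo-3-fluoro-2-iodophenyl)methoxy]dimethylsilane
Conditions: TBSCl, imidazole, DMF, rt
Reagents that add atoms: tert-butyldimethylsilyl chloride CC(C)(C)[Si](C)(C)Cl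
Why: Standard silylation of a primary alcohol; the silyl ether should prevent cyclisation of the alcohol onto the alkyne later and tolerate the Grignard chemistry.

Step 4
Reactants: 6 4-hydroxybenzaldehyde
Product: 7 4-(methoxymethoxy)benzaldehyde
Conditions: MOMCl, i-Pr2NEt, CH2Cl2, 0 °C → rt
Reagents that add atoms: chloromethyl methyl ether COCCl
Why: O-alkylation of a phenol with MOMCl gives an acetal that is stable to base and organometallics and is removed by acid at the end.

Step 5
Reactants: 7 4-(methoxymethoxy)benzaldehyde
Product: 8 1-ethynyl-4-(methoxymethoxy)benzene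
Conditions: dimethyl (1-diazo-2-oxopropyl)phosphonate, K2CO3, MeOH, rt
Reagents that add atoms: dimethyl (1-diazo-2-oxopropyl)phosphonate CC(=O)C(=[N+]=[N-])P(=O)(OC)OC
Why: Ohira–Bestmann (Seyferth–Gilbert) homologation should convert the non-enolisable aryl aldehyde into the terminal alkyne under mild base that the MOM ether tolerates.

Step 6
Reactants: 5 tert-butyl[(4-bromo-3-fluoro-2-iodophenyl)methoxy]dimethylsilane; 8 1-ethynyl-4-(methoxymethoxy)benzene
Product: 9 tert-butyl[(4-bromo-3-fluoro-2-{[4-(methoxymethoxy)phenyl]ethynyl}phenyl)methoxy]dimethylsilane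
Conditions: Pd(PPh3)2Cl2 (cat.), CuI (cat.), Et3N/THF, rt → 40 °C
Reagents that add atoms: none
Why: Sonogashira coupling should occur at the C–I bond only, because oxidative addition to aryl iodides is far faster than to aryl bromides at this temperature.

Step 7
Reactants: 10 4-bromobenzene-1,3-diol
Product: 11 1-bromo-2,4-bis(methoxymethoxy)benzene
Conditions: MOMCl, i-Pr2NEt, CH2Cl2, 0 °C → rt
Reagents that add atoms: chloromethyl methyl ether COCCl
Why: Double O-alkylation of the resorcinol with MOMCl; the ortho MOM ether should also stabilise the derived arylmagnesium by chelation.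

Step 8
Reactants: 12 bis(4-hydroxyphenyl)methanone
Product: 13 bis[4-(methoxymethoxy)phenyl]methanone
Conditions: MOMCl, i-Pr2NEt, CH2Cl2/DMF, 0 °C → rt
Reagents that add atoms: chloromethyl methyl ether COCCl
Why: Double O-alkylation of the acidic para-acyl phenols with MOMCl gives a ketone without acidic protons for the organometallic step.

Step 9
Reactants: 9 tert-butyl[(4-bromo-3-fluoro-2-{[4-(methoxymethoxy)phenyl]ethynyl}phenyl)methoxy]dimethylsilane; 11 1-bromo-2,4-bis(methoxymethoxy)benzene; 13 bis[4-(methoxymethoxy)phenyl]methanone
Product: 18 {4-({[tert-butyl(dimethyl)silyl]oxy}methyl)-2',4'-bis(methoxymethoxy)-3-{[4-(methoxymethoxy)phenyl]ethynyl}-[1,1'-biphenyl]-2-yl}bis[4-(methoxymethoxy)phenyl]methanol, via arylmagnesium bromide 14 (not isolated), via fluoroaryl Grignard reagent 15 (not isolated), via aryne 16 (not isolated), via biarylmagnesium bromide 17 (not isolated)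
Conditions: 11 (2.5 equiv), Mg (excess), LiCl, THF, rt; then 9 added slowly, 60 °C; solution decanted from Mg; then 13 (3 equiv), LaCl3·2LiCl (cat.), 0 °C → rt; aq. NH4Cl
Reagents that add atoms: none
Why: Magnesium inserts into the C–Br bond of 9, and the ortho-fluoroarylmagnesium 15 loses MgBrF at 60 °C to give aryne 16, whose triple bond lies between the two ring carbons that carry the resorcinol ring and the triaryl carbon in the target; Grignard reagent 14 adds to it, and the arylmagnesium 17 so formed is then captured by ketone 13, which makes the bond between the central ring and the future methide carbon and joins the two halves of the molecule. The closest known reaction type is the Hart terphenyl synthesis and the related one-pot 2-biarylmagnesium/electrophile sequences (aryl Grignard addition to an aryne made from an ortho-dihaloarene and magnesium, then trapping of the new Grignard reagent), finished here by an ordinary Grignard addition to a diaryl ketone. No ring is closed and no stereocentre is formed. The selectivity that matters is the direction of addition to the unsymmetrical aryne: the sp carbon of the arylethynyl group on the ring carbon next to the triple bond withdraws electrons inductively, so the aryne carbon remote from it is the more electrophilic one and the carbanion develops next to the alkyne, as in the second addition of the Hart reaction, where the nucleophile also enters remote from the substituent already in place; the ortho-substituted nucleophile 14 avoids the flanked carbon for steric reasons as well. Slow addition of 9 into an excess of 14 should keep 15 from adding to its own aryne, removal of the magnesium metal before the ketone is added avoids pinacol reduction, and LaCl3·2LiCl should help the doubly ortho-substituted 17 to add to the electron-rich ketone.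

Step 10
Reactants: 18 {4-({[tert-butyl(dimethyl)silyl]oxy}methyl)-2',4'-bis(methoxymethoxy)-3-{[4-(methoxymethoxy)phenyl]ethynyl}-[1,1'-biphenyl]-2-yl}bis[4-(methoxymethoxy)phenyl]methanol
Product: 19 Selaginellin F, 4-{[2',4'-dihydroxy-4-(hydroxymethyl)-3-[(4-hydroxyphenyl)ethynyl]-[1,1'-biphenyl]-2-yl](4-hydroxyphenyl)methylidene}cyclohexa-2,5-dien-1-one
Conditions: HCl, MeOH/THF, 45 °C; then aq. NaHCO3 to pH 6–7
Reagents that add atoms: none
Why: Acidic methanolysis should cleave the silyl ether and the five aryl MOM acetals, while the bis(para-oxyphenyl) carbinol ionises to the trityl cation, which loses a phenolic proton on neutralisation to give the quinone methide (fuchsone formation).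

**Compound list**

1 | 2-amino-4-bromo-3-fluorobenzoic acid | Nc1c(F)c(Br)ccc1C(=O)O | starting material
2 | 3-bromo-6-carboxy-2-fluorobenzenediazonium chloride | OC(=O)c1ccc(Br)c(F)c1[N+]#N.[Cl-] | intermediate
3 | 4-bromo-3-fluoro-2-iodobenzoic acid | OC(=O)c1ccc(Br)c(F)c1I | intermediate
4 | (4-bromo-3-fluoro-2-iodophenyl)methanol | OCc1ccc(Br)c(F)c1I | intermediate
5 | tert-butyl[(4-bromo-3-fluoro-2-iodophenyl)methoxy]dimethylsilane | CC(C)(C)[Si](C)(C)OCc1ccc(Br)c(F)c1I | intermediate
6 | 4-hydroxybenzaldehyde | O=Cc1ccc(O)cc1 | starting material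
7 | 4-(methoxymethoxy)benzaldehyde | COCOc1ccc(C=O)cc1 | intermediate
8 | 1-ethynyl-4-(methoxymethoxy)benzene | COCOc1ccc(C#C)cc1 | intermediate
9 | tert-butyl[(4-bromo-3-fluoro-2-{[4-(methoxymethoxy)phenyl]ethynyl}phenyl)methoxy]dimethylsilane | CC(C)(C)[Si](C)(C)OCc1ccc(Br)c(F)c1C#Cc1ccc(OCOC)cc1 | intermediate
10 | 4-bromobenzene-1,3-diol | Oc1ccc(Br)c(O)c1 | starting material
11 | 1-bromo-2,4-bis(methoxymethoxy)benzene | COCOc1ccc(Br)c(OCOC)c1 | intermediate
12 | bis(4-hydroxyphenyl)methanone | O=C(c1ccc(O)cc1)c1ccc(O)cc1 | starting material
13 | bis[4-(methoxymethoxy)phenyl]methanone | O=C(c1ccc(OCOC)cc1)c1ccc(OCOC)cc1 | intermediate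
14 | [2,4-bis(methoxymethoxy)phenyl]magnesium bromide | COCOc1ccc([Mg]Br)c(OCOC)c1 | intermediate
15 | [4-({[tert-butyl(dimethyl)silyl]oxy}methyl)-2-fluoro-3-{[4-(methoxymethoxy)phenyl]ethynyl}phenyl]magnesium bromide | CC(C)(C)[Si](C)(C)OCc1ccc([Mg]Br)c(F)c1C#Cc1ccc(OCOC)cc1 | intermediate
16 | tert-butyl[(2-{[4-(methoxymethoxy)phenyl]ethynyl}-3,4-didehydrophenyl)methoxy]dimethylsilane (aryne) | CC(C)(C)[Si](C)(C)OCC1=C(C#Cc2ccc(OCOC)cc2)C#CC=C1 | intermediate
17 | [4-({[tert-butyl(dimethyl)silyl]oxy}methyl)-2',4'-bis(methoxymethoxy)-3-{[4-(methoxymethoxy)phenyl]ethynyl}-[1,1'-biphenyl]-2-yl]magnesium bromide | CC(C)(C)[Si](C)(C)OCc1ccc(-c2ccc(OCOC)cc2OCOC)c([Mg]Br)c1C#Cc1ccc(OCOC)cc1 | intermediate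
18 | {4-({[tert-butyl(dimethyl)silyl]oxy}methyl)-2',4'-bis(methoxymethoxy)-3-{[4-(methoxymethoxy)phenyl]ethynyl}-[1,1'-biphenyl]-2-yl}bis[4-(methoxymethoxy)phenyl]methanol | CC(C)(C)[Si](C)(C)OCc1ccc(-c2ccc(OCOC)cc2OCOC)c(C(O)(c2ccc(OCOC)cc2)c2ccc(OCOC)cc2)c1C#Cc1ccc(OCOC)cc1 | intermediate
19 | Selaginellin F, 4-{[2',4'-dihydroxy-4-(hydroxymethyl)-3-[(4-hydroxyphenyl)ethynyl]-[1,1'-biphenyl]-2-yl](4-hydroxyphenyl)methylidene}cyclohexa-2,5-dien-1-one | O=C1C=CC(=C(c2ccc(O)cc2)c2c(-c3ccc(O)cc3O)ccc(CO)c2C#Cc2ccc(O)cc2)C=C1 | target

**Summary**

Total step count: 10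
Longest linear sequence: 6 steps (steps 1, 2, 3, 6, 9, 10)

**Steps most likely to fail**

Step 9. The doubly ortho-substituted arylmagnesium 17 may be protonated, or the ketone may be used up by the excess of the simpler Grignard reagent 14, before 17 adds to the electron-rich ketone; incomplete control of the direction of addition to the aryne would also show at this point as isomeric carbinols. The fallback sets out from 9 and comes back to the route at 18. The aryne addition is run as in step 9 (14, 15, 16 and 17 formed in the same way), but 17 is quenched with iodine instead of the ketone, which should give the aryl iodide tert-butyl[(2-iodo-2',4'-bis(methoxymethoxy)-3-{[4-(methoxymethoxy)phenyl]ethynyl}-[1,1'-biphenyl]-4-yl)methoxy]dimethylsilane F1, which is purified free of all other organometallic material. Iodine–lithium exchange with t-BuLi (2 equiv) in Et2O/THF at −78 °C should then give the more reactive aryllithium [4-({[tert-butyl(dimethyl)silyl]oxy}methyl)-2',4'-bis(methoxymethoxy)-3-{[4-(methoxymethoxy)phenyl]ethynyl}-[1,1'-biphenyl]-2-yl]lithium F2, to which ketone 13 is added as the only electrophile partner, giving 18 after aqueous work-up.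

Step 10. Under protic acid the methoxymethyl cation set free from five acetals may be captured by the very electron-rich resorcinol ring, and the alkyne next to the freed benzylic alcohol may be hydrated or cyclised. The fallback sets out from 18 and comes back to the route at 19. The aryl MOM ethers are first removed under aprotic, buffered silyl-transfer conditions (TMSOTf, 2,2'-bipyridyl, CH2Cl2/MeCN, 0 °C → rt, then water), which should spare the silyl ether and give the quinone methide 4-{[4-({[tert-butyl(dimethyl)silyl]oxy}methyl)-2',4'-dihydroxy-3-[(4-hydroxyphenyl)ethynyl]-[1,1'-biphenyl]-2-yl](4-hydroxyphenyl)methylidene}cyclohexa-2,5-dien-1-one F3. The benzylic silyl ether is then cleaved separately with HF·pyridine in THF/pyridine at 0 °C, giving 19.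

Step 6. Oxidative addition at the C–I bond flanked by two ortho substituents may be slow enough for oxidative homocoupling of the alkyne and coupling at the C–Br bond to compete. The fallback sets out from 8 (with 5) and comes back to the route at 9. Alkyne 8 is converted with CuI in aqueous ammonia/ethanol into the isolated copper(I) [4-(methoxymethoxy)phenyl]acetylide F4, which is heated with iodide 5 in pyridine (Castro–Stephens coupling, no palladium). This should substitute the aryl iodide only and give 9.

**Further compounds**

F1 | step 9 | tert-butyl[(2-iodo-2',4'-bis(methoxymethoxy)-3-{[4-(methoxymethoxy)phenyl]ethynyl}-[1,1'-biphenyl]-4-yl)methoxy]dimethylsilane | CC(C)(C)[Si](C)(C)OCc1ccc(-c2ccc(OCOC)cc2OCOC)c(I)c1C#Cc1ccc(OCOC)cc1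
F2 | step 9 | [4-({[tert-butyl(dimethyl)silyl]oxy}methyl)-2',4'-bis(methoxymethoxy)-3-{[4-(methoxymethoxy)phenyl]ethynyl}-[1,1'-biphenyl]-2-yl]lithium | CC(C)(C)[Si](C)(C)OCc1ccc(-c2ccc(OCOC)cc2OCOC)c([Li])c1C#Cc1ccc(OCOC)cc1
F3 | step 10 | 4-{[4-({[tert-butyl(dimethyl)silyl]oxy}methyl)-2',4'-dihydroxy-3-[(4-hydroxyphenyl)ethynyl]-[1,1'-biphenyl]-2-yl](4-hydroxyphenyl)methylidene}cyclohexa-2,5-dien-1-one | O=C1C=CC(=C(c2ccc(O)cc2)c2c(-c3ccc(O)cc3O)ccc(CO[Si](C)(C)C(C)(C)C)c2C#Cc2ccc(O)cc2)C=C1
F4 | step 6 | copper(I) [4-(methoxymethoxy)phenyl]acetylide | COCOc1ccc(C#C[Cu])cc1
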